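A small charge of protic impurity stood in each earlier flask, and we want to know what it costs in links.

all flasks: first end groups 0.21 M; second end groups 0.206 M

| run | protic impurity | remark | time |
|---|---|---|---|
| violet | 0.010 M | run made earlier |  |
| amber | 0.017 M | run made earlier |  |
| teal | 0.021 M | run made earlier |  |
| west | 0.0105 M |  | 2.0 h |
| north-east | 0.0300 M |  | 8.0 h |

| violet: time / min | violet: links / % | amber: time / min | amber: links / % | teal: time / min | teal: links / % |
|---|---|---|---|---|---|
| 8.00 | 13 | 8.00 | 13 | 8.00 | 13 |
| 20.0 | 21 | 20.0 | 24 | 20.0 | 23 |
| 40.0 | 31 | 40.0 | 31 | 40.0 | 30 |
| 60.0 | 36 | 60.0 | 35 | 60.0 | 32 |
| 80.0 | 32 | 80.0 | 34 | 80.0 | 35 |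

(readings scatter by 1.5 percentage points)

1. the flask that ends with the higher amount of links, in percent of the first end groups charged, or "neither" when 2 percentage points or less lies between them (west / north-east / neither)
2. final links, as a percentage of the first end groups charged, in west
3. final links, as a percentage of the first end groups charged, in north-east

We keep the books in fractions of the first end groups charged. We assume, as our own guess, that each unit of protic impurity takes one first end group. The first entry is then the impurity's claim, its charge over the charge of first end groups: 14.3 % in north-east and 5.00 % in west. This claim rose from 4.76 % in violet to 10.0 % in teal, twice as much. Yet the last two readings of links average 34.0 % in violet and 33.5 % in teal, a gap well inside the scatter of 1.5 percentage points on a single reading.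

The second entry is links, read as 34.0 % from the last two readings of violet, amber and teal. The last entry is what no reading shows, 66.0 % of the charge. The north-east claim is smaller than this and leaves 51.7 % open, while the west claim leaves 61.0 %, so in our estimate both claims fit inside the last entry and we enter no loss of links for them.

Second end groups stand at 98.1 % of the charge. In north-east, first end groups net of the claim stand lower, at 85.7 %, which on our reckoning makes them the limiting reagent there, and that still lies above the links entry. Both flasks also run longer than the last reading at 80.0 min. We therefore commit to about 34.0 % of links in each, with neither ahead.

The forecast also says neither, with 34 % (32 % to 37 %) in west and 33 % (25 % to 37 %) in north-east, the latter below our figure, on the ground “If the impurity stays harmless, the longer 8 h adds nothing”.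

The flask gives 35.0 % of links in west and 34.7 % in north-east, so the answer is neither, by these steps:

    first end groups + second end groups → links (k = 0.00190 M⁻¹ s⁻¹)
    first end groups + second end groups → rings, rate k2*[first end groups] as long as [second end groups] is above zero (k = 2.60 × 10⁻⁴ s⁻¹)
    second end groups ⇌ dormant form (K = 0.790, k = 5.60 × 10⁻⁵ s⁻¹)
    first end groups + protic impurity → quenched substrate (k = 0.00720 M⁻¹ s⁻¹)

North-east ends with 13.6 % of quenched substrate against its claim of 14.3 %, and with 51.7 % of rings in the entry no reading saw. The claim serves once more on a neighbour of north-east charged with 0.12 M of protic impurity. Its claim is 57.1 %, and that flask ends with 45.5 % of quenched substrate, 20 % of its own impurity charge still unused, and links lower than in north-east, at 27.0 %.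

Readings and results stem from a simulated flask with constants of no real substance.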